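In a one-step world, starting material + partner → target, and every point of starting material lost is a point of target. We test that on two runs and then build up the flask.

| flask | starting material | partner | transfer agent | protic impurity | initiator | remark | time |
|---|---|---|---|---|---|---|---|
| teal | 0.20 M | 0.12 M | 0.20 M | 0.020 M | 4.4 mM | run made earlier |  |
| red | 0.20 M | 0.18 M | 0.20 M | 0.020 M | 4.4 mM | run made earlier |  |
| theta | 0.20 M | 0.240 M | 0.200 M | 0.0200 M | 4.4 mM |  | 30 h |
| gamma | 0.20 M | 0.240 M | 0.200 M | 0.0200 M | 4.4 mM |  | 20 h |
| beta | 0.20 M | 0.240 M | 0.200 M | 0.0200 M | 4.4 mM |  | 50 h |

| run | time / h | side product / % | starting material / % | first chain carrier / % | target / % |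
|---|---|---|---|---|---|
| teal | 6.00 | 0.7 | 97.5 | 0.9 | 1.9 |
| teal | 12.0 | 1.7 | 97.2 | 0.4 | 3.4 |
| teal | 20.0 | 0.9 | 94.7 | 0.2 | 4.2 |
| teal | 25.0 | 1.5 | 93.4 | 0.1 | 4.8 |
| red | 6.00 | 0.2 | 97.1 | 0 | 2.6 |
| red | 12.0 | 0.4 | 94.9 | 0 | 5.1 |
| red | 20.0 | 1.7 | 92.3 | 1.0 | 5.6 |
| red | 25.0 | 1.8 | 92.4 | 0.3 | 6.6 |

(standard deviation of a reading: 0.5 percentage points)

- in percentages every species weighs as the starting material in it: one ended chains A counts as two
- the numbers in the tables scatter with a standard deviation of 0.5 percentage points
- on the list of suspects stand: partner + first chain carrier -> target + second chain carrier; transfer agent + first chain carrier -> side product + idle radical; 2 idle radical -> ended radicals; 2 first chain carrier -> ended chains A; starting material + initiating radical -> capped initiator + first chain carrier; partner <-> dormant form; 2 second chain carrier -> ended chains B; partner + protic impurity -> quenched reagent; initiator -> 2 initiating radical; starting material + second chain carrier -> by-product + first chain carrier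

* which of these there is most of at the end, counted by the starting material in it, theta (target / starting material / first chain carrier / side product)
* which of these there is most of at the end, counted by the starting material in it, gamma (target / starting material / first chain carrier / side product)
* which of these there is most of at the end, counted by the starting material in it, beta (target / starting material / first chain carrier / side product)
* how much there is at the end of the one of these that leads, in percent of the starting material charged: theta
* how much there is at the end of the one of these that leads, in percent of the starting material charged: gamma
* how much there is at the end of the one of these that leads, in percent of the starting material charged: beta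

1. The main step alone. In teal at 25.0 h, target reads 0.727 of the starting material lost, not 1, and side product stands beside it.

2. Add the transfer step. First chain carrier now has two exits: target forms at a[partner][first chain carrier], side product at b[transfer agent][first chain carrier]. Dividing one rate by the other removes the carrier, and time goes with it as far as [partner] and [transfer agent] hold steady. So we call target over side product ρ, the selectivity factor, and read it as a ratio of totals. The scatter of 0.5 percentage points weighs heavily on the side-product readings, so we sum the four times: ρ is 2.98 in teal and 4.85 in red, larger in red, the run with more partner.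

3. Add the impurity. It can take partner mole for mole, so we count the charge of partner minus the charge of impurity. ρ per molarity of that net partner is 29.8 L mol⁻¹ in teal and 30.3 L mol⁻¹ in red, about equal. We assume the dormant form holds a fixed share of partner, which then sits inside this constant. Their mean, s = 30.1 L mol⁻¹, a reading that carries the scatter of its sums, is the net-partner selectivity constant, for transfer agent at 0.200 M.

4. Add the rest. For the new recipe, ρ = s([partner] − [impurity]) at charge = 6.61. Side product at 20.0 h reads 0.9 % in teal and 1.7 % in red, with no trend in partner beyond the scatter, so we take 1.30 %. Starting material lost is side product times (1 + ρ), which leaves 90.1 % in gamma by our reckoning, with starting material leading.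

5. The forecast also names starting material as the leader in each flask. It gives 91 % for gamma (89 % to 92.5 %), 89 % for theta (86.5 % to 91 %) and 87.5 % for beta (83.5 % to 90 %), on the ground that “the chain is dying and has a plateau”. For gamma it stands 0.9 points above ours.

6. The flasks give starting material in the lead: 90.3 % in gamma, 87.1 % in theta and 82.5 % in beta, the last below the forecast.

    partner + first chain carrier → target + second chain carrier (k = 4.90 × 10⁵ L mol⁻¹ min⁻¹)
    transfer agent + first chain carrier → side product + idle radical (kL = 36000 L mol⁻¹ min⁻¹)
    2 idle radical → ended radicals (k = 1.00 × 10⁷ L mol⁻¹ s⁻¹)
    2 first chain carrier → ended chains A (k = 2.00 × 10⁸ L mol⁻¹ s⁻¹)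
    starting material + initiating radical → capped initiator + first chain carrier (k = 80000 L mol⁻¹ s⁻¹)
    partner ⇌ dormant form (K = 1.70, k = 0.00750 min⁻¹)
    2 second chain carrier → ended chains B (k = 2.00 × 10⁸ L mol⁻¹ s⁻¹)
    partner + protic impurity → quenched reagent (k = 0.0620 L mol⁻¹ min⁻¹)
    initiator → 2 initiating radical (k = 3.10 × 10⁻⁴ min⁻¹)
    starting material + second chain carrier → by-product + first chain carrier (k = 1.20 × 10⁵ L mol⁻¹ s⁻¹)

Gamma's own target and side product give ρ = 6.13, against our 6.61. Side product is a small entry at 1.37 %, yet the step making it is what keeps starting material in the lead: it turns first chain carrier into idle radical, and with that step taken away gamma keeps 3.10 % of its starting material instead of 90.3 %. A neighbour of gamma charged with 0.80 M of starting material has the same net partner, and its target and side product give ρ = 6.13.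

All runs are simulated from invented constants; the scatter is artificial.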